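The data stem from a simulated flask with made-up constants; scatter was added.

**The decision.** If this run is repeated with 94.0 mM of reagent on 47 mM of substrate, we must choose between leaving it longer and changing the charge, and that choice hangs on what stopped the earlier runs.

| flask | substrate | reagent | remark | time |
|---|---|---|---|---|
| Saturday's | 24 mM | 94 mM | run made earlier |  |
| Thursday's | 94 mM | 94 mM | run made earlier |  |
| Sunday's | 47 mM | 140 mM | run made earlier |  |
| flask | 47 mM | 94.0 mM |  | 2.0 h |

| run | time / min | mono adduct / % | double product / % | tris adduct / % |
|---|---|---|---|---|
| Saturday's | 20.0 | 14 | 21 | 22 |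
| Saturday's | 40.0 | 18 | 17 | 24 |
| Saturday's | 60.0 | 17 | 17 | 26 |
| Saturday's | 80.0 | 16 | 19 | 23 |
| Saturday's | 90.0 | 17 | 20 | 23 |
| Saturday's | 120 | 19 | 21 | 23 |
| Thursday's | 10.0 | 18 | 11 | 4 |
| Thursday's | 15.0 | 20 | 11 | 6 |
| Thursday's | 25.0 | 20 | 14 | 7 |
| Thursday's | 40.0 | 19 | 12 | 5 |
| Thursday's | 80.0 | 17 | 13 | 8 |
| Thursday's | 120 | 18 | 10 | 5 |
| Sunday's | 25.0 | 17 | 20 | 20 |
| Sunday's | 50.0 | 18 | 16 | 20 |
| Sunday's | 80.0 | 17 | 19 | 15 |
| Sunday's | 90.0 | 16 | 19 | 18 |
| Sunday's | 120 | 20 | 16 | 18 |

(each reading ± 1.5 percentage points)

- the reaction counts as stopped when no species that holds the substrate changes by six tenths of a point or more over the second half of the time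

1. at 2.0 h, what has stopped the reaction, if anything has (forward and back rates have come level / all of the substrate has reacted / it is still moving / the reagent has run out first)
2. the mono adduct standing at 2.0 h, as a percentage of the substrate charged
3. the double product standing at 2.0 h, as a percentage of the substrate charged
4. the tris adduct standing at 2.0 h, as a percentage of the substrate charged

**Capture share.** From their first readings on, the earlier runs show no clear trend beyond a scatter of 1.5 percentage points. So we average each run and count the reagent standing in adducts: one per mono adduct, two per double product, 3 per tris adduct. As a share of the reagent charged, this gives 0.321 on Saturday, 0.598 on Thursday and 0.363 on Sunday.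

**Free or gone?** Sunday's run has 89.1 mM of reagent outside these adducts, more than Saturday's 63.8 mM. Yet its tris-to-double reading is 1.01 against Saturday's 1.23. We therefore read that reagent as spent on something unmeasured, not as free.

**Loss slope.** Reagent outside per reagent captured is 0.671 on Thursday and 1.75 on Sunday. Between these two runs, each extra unit of reagent per substrate charged adds 0.547 to that ratio, and we call this the loss slope. For this flask we reckon a capture share of 0.451, with 51.6 mM of the reagent outside the three measured adducts and read as spent, not free. We would keep the time, change the charge if more adduct is wanted, and read the reagent at the first sample.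

The forecast gives 18.5% mono adduct, 15.5% double product and 12% tris adduct, answers the question of the stop with forward and back rates have come level, and says “the reaction stops because forward and back rates level”; on the stop we differ, since we read the reagent as spent.

**The result.** At 2.0 h the flask stands at 18.8% mono adduct, 16.3% double product and 12.8% tris adduct, and the stop is this: the reagent has run out first. As limiting reagent it is down to 0.00577% of its charge at 0.200 h.

    substrate + reagent → mono adduct (k = 0.163 M⁻¹ s⁻¹)
    reagent + tris adduct → tetra adduct (k = 0.0673 M⁻¹ s⁻¹)
    reagent + mono adduct → double product (k = 0.492 M⁻¹ s⁻¹)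
    reagent + double product → tris adduct (k = 0.419 M⁻¹ s⁻¹)
    2 reagent → homo dimer (k = 0.156 M⁻¹ s⁻¹)

**Next flask.** In this flask the three measured adducts hold a capture share of 0.449, against our 0.451. With 120 mM of substrate on the same reagent, the loss slope gives a capture share of 0.644. That neighbour stands at 18.3% mono adduct, 10.0% double product and 4.05% tris adduct, a capture share of 0.644.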